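**Retrosynthetic overview**
1. Numbering: carbocycle C1 (ketone), C2, C3–C4 (oxirane, methyl C15 on C4), C5, C6 (lactone O), C7, C8 (OH), C9 (angelate), C10 (=C14H2); lactone carbons C11 (=C13H2) and C12.
2. Feature: with C8 as a ketone and C3=C4 as an E alkene, the ten-membered carbocycle is a cyclodec-5-enone. Joining C3 to C8 and cutting C5–C6 gives the six-membered ring C1, C2, C3, C8, C9, C10, which is the ring of (R)-carvone; its isopropenyl group supplies C4, C5 and C15.
3. Late stage, backwards: C1 ketone from the allylic alcohol; oxirane from the E C3=C4 alkene under catalyst control; C13 by lactone methylenation; lactone from O6 and a C7 acetate arm; angelate on C9; C9–OH and C10=C14 from a C9–C10 oxirane set threo to the C8 alcohol; C8 alcohol by chelation-controlled reduction; C11–C12 by alkylation at C7.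
4. Key disconnection: C5–C6, made by anionic oxy-Cope rearrangement of the carvone-derived trans-1,2-dialkenylcyclohexenol 17, which cuts C3–C8 and sets C6.
5. Ring order: six-membered ring bought with carvone, ten-membered ring (step 9), γ-lactone (step 17), oxirane (step 19).

Key step: step 9

Remark: angelic acid and the D-fructose-derived ketone of step 19 are taken as commercial; the locants above are used for every intermediate, and C1 is carried as a silyl ether cis to the isopropenyl-derived carbons until it becomes the ketone in the last step.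

**Step 1**
Reactants: 1 (R)-carvone
Product: 2 (1R,5R)-cis-carveol
Conditions: NaBH4, CeCl3·7H2O, MeOH, −20 °C
Reagents that add atoms: none
Why: Luche 1,2-reduction of the enone; hydride adds axially to the half-chair with the isopropenyl group equatorial, so the C1 alcohol is set equatorial and cis to the isopropenyl group.

**Step 2**
Reactants: 2 (1R,5R)-cis-carveol
Product: 3 cis-epoxy alcohol (C9–C10 oxirane syn to the C1 hydroxyl)
Conditions: VO(acac)2 (2 mol %), t-BuOOH (decane), CH2Cl2, 0 °C → rt
Reagents that add atoms: tert-butyl hydroperoxide, CC(C)(C)OO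
Why: Hydroxyl-directed vanadium-catalysed epoxidation of an allylic alcohol; the vanadate ester delivers oxygen only to the ring alkene and from the face of the C1 hydroxyl, which sets C9 and C10 with the oxirane cis to the isopropenyl group and leaves that group untouched.

**Step 3**
Reactants: 3 cis-epoxy alcohol
Product: 4 tert-butyldimethylsilyl ether of 3
Conditions: t-BuMe2SiCl, imidazole, DMF, rt
Reagents that add atoms: tert-butyldimethylsilyl chloride, CC(C)(C)[Si](C)(C)Cl
Why: Imidazole-mediated silylation of a secondary alcohol; no stereocentre is touched and the C1 oxygen stays masked until step 20.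

**Step 4**
Reactants: 4 epoxy silyl ether
Product: 7 tertiary C10 allylic alcohol with C8=C9, via hydroxy selenide 5 (not isolated), via selenoxide 6 (not isolated)
Conditions: (PhSe)2, NaBH4, EtOH, 0 → 78 °C; then H2O2 (30 %), pyridine, THF, 0 °C → rt
Reagents that add atoms: none
Why: Epoxide-to-allylic-alcohol conversion by selenide opening and selenoxide syn-elimination; phenylselenide opens the oxirane at secondary C9 in the trans-diaxial sense (Fürst–Plattner rule, isopropenyl equatorial because the oxirane is cis to it), and the selenoxide can only eliminate toward C8, which gives the C8=C9 alkene and the tertiary C10 alcohol.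

**Step 5**
Reactants: 7 tertiary allylic alcohol
Product: 8 (4R,6R)-4-(tert-butyldimethylsilyloxy)-3-methyl-6-(prop-1-en-2-yl)cyclohex-2-en-1-one
Conditions: [C5H5NH][CrO3Cl] (pyridinium chlorochromate), NaOAc, 4 Å MS, CH2Cl2, rt
Reagents that add atoms: none
Why: Dauben–Babler oxidative transposition; the tertiary allylic chromate ester undergoes a [3,3] shift to the secondary C8 chromate, which is oxidised to the C8 ketone conjugated with C9=C10, and the acetate buffer keeps the α-isopropenyl centre C3 from epimerising or moving into conjugation.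

**Step 6**
Reactants: 9 4-methoxybenzyl alcohol; 10 trichloroethylene
Product: 13 (E)-1,2-dichlorovinyl 4-methoxybenzyl ether, via potassium 4-methoxybenzyl oxide 11 (not isolated), via dichloroethyne 12 (not isolated)
Conditions: KH, THF, 0 °C; then 10, −50 °C → rt
Reagents that add atoms: none
Why: Alkoxide-induced elimination of HCl from trichloroethylene followed by anti addition of the alcohol to the dichloroethyne so formed (the addition–elimination route to 1,2-dichlorovinyl ethers), which gives the E ether needed as precursor of a lithium alkynyl ether.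

**Step 7**
Reactants: 13 (E)-1,2-dichlorovinyl 4-methoxybenzyl ether; 8 enone
Product: 16 alkynyl carbinol, via chloroethynyl 4-methoxybenzyl ether 14 (not isolated), via lithium (4-methoxybenzyloxy)ethynide 15 (not isolated)
Conditions: 13, n-BuLi (2.2 equiv), THF, −78 → −40 °C; then 8, −78 °C; aq. NaHCO3
Reagents that add atoms: none
Why: Dehydrochlorination and chlorine–lithium exchange give the lithium alkynyl ether, a weakly basic nucleophile that adds 1,2 to the enone from the equatorial direction, anti to the pseudo-equatorial α'-isopropenyl group (as organometallic additions to menthone-type 2-substituted cyclohexanones do), which sets C8 with the alkynyl group trans to the isopropenyl group and the hydroxyl cis to it.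

**Step 8**
Reactants: 16 alkynyl carbinol
Product: 17 (1R,4R,6R)-4-(tert-butyldimethylsilyloxy)-1-[(E)-2-(4-methoxybenzyloxy)ethenyl]-3-methyl-6-(prop-1-en-2-yl)cyclohex-2-en-1-ol
Conditions: LiAlH4, THF, 0 °C → rt; aq. KNaC4H4O6 (Rochelle salt)
Reagents that add atoms: none
Why: Alkoxide-directed trans-hydroalumination of a propargylic alcohol; hydride and, after protonolysis, hydrogen add anti across C6≡C7 and give the E enol ether, which is made this way because an (E)-2-alkoxyvinyllithium would lose alkoxide by anti β-elimination before it could add to the ketone.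

**Step 9**
Reactants: 17 dienol
Product: 20 (2Z,4R,6E,9R)-4-(tert-butyldimethylsilyloxy)-9-(4-methoxybenzyloxy)-3,7-dimethylcyclodeca-2,6-dien-1-one, via potassium alkoxide 18 (not isolated), via potassium enolate 19 (not isolated)
Conditions: KH, 18-crown-6, THF, 0 °C → rt; then sat. aq. NH4Cl, −78 °C
Reagents that add atoms: none
Why: KH deprotonates the tertiary C8 alcohol and the crown ether frees the alkoxide, whose charge weakens the C3–C8 bond so that the 1,5-diene C6=C7–C8–C3–C4=C5 undergoes a concerted [3,3] shift near room temperature, forming C5–C6 and the C7=C8 enolate, which is protonated at C7 on quench. The closest known reaction is the anionic oxy-Cope ring expansion of trans-1,2-dialkenylcyclohexanols to cyclodec-5-enones. The ten-membered ring is not closed end to end: the six-membered ring grows by the four carbons C4–C7 as its C3–C8 bond is cut. C6 is set by chirality transfer from C3 and C8 through a chair transition state in which both ring bonds (C8–C9, C3–C2) and the E enol ether oxygen are equatorial, which gives 6R, and the equatorial C2 on C3 fixes the E geometry of C3=C4. The step needs the exocyclic enol ether and not the ring alkene C9=C10 to take part, which the trans diequatorial arrangement from step 7 secures because the ring alkene could only react through a bridged boat. It also needs the β-alkoxy enolate to survive: the C6–O bond lies about 30° from the enolate plane in the conformer first formed, and a cold quench keeps E1cB loss of 4-methoxybenzyl oxide slow.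

**Step 10**
Reactants: 20 dienone; 21 tert-butyl bromoacetate
Product: 23 keto ester (CH2CO2t-Bu on C7, trans to the C6 ether oxygen), via lithium enolate 22 (not isolated)
Conditions: LiN(iPr)2, THF, −78 °C; then 21, DMPU, −78 → −40 °C
Reagents that add atoms: none
Why: Kinetic deprotonation of the enone occurs at the α' carbon C7, and SN2 alkylation of the cross-conjugated lithium enolate by the α-bromo ester is expected on the outer face of the ring enolate, anti to the transannular C3=C4 unit, which sets C7 with the C7–C11 bond trans to the C6 oxygen.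

**Step 11**
Reactants: 23 keto ester
Product: 24 C8 allylic alcohol (OH 1,3-syn to O6, trans to C11)
Conditions: Zn(BH4)2, Et2O, −30 °C
Reagents that add atoms: none
Why: Chelation-controlled 1,2-reduction of the enone; zinc ties the C8 carbonyl to the C6 ether oxygen in a six-membered chelate that holds the C7 side chain axial, so hydride adds anti to that chain and sets the C8 alcohol syn to O6, while the tert-butyl ester is neither reduced nor closed onto the new hydroxyl.

**Step 12**
Reactants: 24 allylic alcohol
Product: 25 epoxy alcohol (C9–C10 oxirane anti to the C8 hydroxyl)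
Conditions: Ti(OiPr)4 (30 mol %), t-BuOOH (decane), 4 Å MS, CH2Cl2, −20 °C
Reagents that add atoms: tert-butyl hydroperoxide, CC(C)(C)OO
Why: Hydroxyl-directed titanium-catalysed epoxidation without a chiral ligand; only the alkene allylic to the free hydroxyl reacts, and 1,3-allylic strain between C8 and the cis C1 substituent of the Z alkene keeps H8 in the alkene plane so that oxygen arrives from the hydroxyl side and gives the threo epoxy alcohol, which sets C9 (and C10 for the time being).

**Step 13**
Reactants: 25 epoxy alcohol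
Product: 26 C8 triethylsilyl ether
Conditions: Et3SiCl, imidazole, 4-(dimethylamino)pyridine (cat.), DMF, rt
Reagents that add atoms: chlorotriethylsilane, CC[Si](Cl)(CC)CC
Why: Silylation of the only free hydroxyl under non-acidic conditions that leave the oxirane and the tert-butyl ester alone, so that O8 is told apart from the C9 hydroxyl that appears next.

**Step 14**
Reactants: 26 epoxy silyl ether
Product: 27 C9 allylic alcohol with exocyclic C10=C14
Conditions: Cp2TiCl2 (2.5 equiv), Mn dust, THF, rt; then 26, rt; aq. KH2PO4
Reagents that add atoms: none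
Why: Epoxide isomerisation by the trivalent titanium reagent Cp2TiCl; homolysis of the tertiary C10–O bond gives the C10 radical, which is trapped by a second titanium centre and loses a β-hydrogen from the unhindered C14 methyl, so the C10=C14 alkene forms while the C9–O bond and its configuration are kept.

**Step 15**
Reactants: 27 C9 allylic alcohol; 28 angelic acid
Product: 30 C9 angelate, via angelic 2,4,6-trichlorobenzoic anhydride 29 (not isolated)
Conditions: 28, 2,4,6-Cl3C6H2COCl, Et3N, PhMe, rt; then 27, 80 °C
Reagents that add atoms: none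
Why: Yamaguchi-type esterification through the mixed anhydride acylates the only free hydroxyl and avoids the Z to E isomerisation of the angeloyl group that more basic acylation conditions cause.

**Step 16**
Reactants: 30 angelate
Product: 31 C6 hydroxy ester
Conditions: DDQ (2,3-dichloro-5,6-dicyano-1,4-benzoquinone), CH2Cl2/pH 7 phosphate buffer, 0 °C
Reagents that add atoms: none
Why: Oxidative cleavage of the 4-methoxybenzyl ether (hydride abstraction by the quinone and hydrolysis of the oxocarbenium ion) frees O6 without touching the silyl ethers, the esters or the alkenes.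

**Step 17**
Reactants: 31 hydroxy ester
Product: 32 trans-fused γ-lactone
Conditions: camphor-10-sulfonic acid (10 mol %), PhMe, 40 °C
Reagents that add atoms: none
Why: Acid-catalysed intramolecular transesterification; the C6 hydroxyl closes the five-membered lactone on the ester carbonyl (5-exo-trig) with loss of tert-butanol, and O8 is silylated so that only the 6,12-lactone can form.

**Step 18**
Reactants: 32 lactone
Product: 36 α-methylene lactone, via lithium lactone enolate 33 (not isolated), via aminomethyl lactone 34 (not isolated), via ammonium iodide 35 (not isolated)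
Conditions: LiN(SiMe3)2, THF, −78 °C; CH2=NMe2+ I−, −78 °C → rt; then MeI, MeOH, rt; then aq. NaHCO3, CH2Cl2, rt
Reagents that add atoms: N,N-dimethylmethyleneiminium iodide (Eschenmoser's salt), C=[N+](C)C.[I-]
Why: Eschenmoser methylenation; the lactone CH2 (C11) is the only position deprotonated under these kinetic conditions (the angelate has no α-hydrogen), its enolate is aminomethylated by the iminium salt, and N-methylation followed by base-induced elimination of trimethylamine gives the C11=C13 alkene.

**Step 19**
Reactants: 36 α-methylene lactone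
Product: 37 (3R,4R)-epoxide
Conditions: 1,2:4,5-di-O-isopropylidene-β-D-erythro-2,3-hexodiulo-2,6-pyranose (30 mol %), KHSO5 (Oxone), K2CO3, Bu4NHSO4, MeCN/CH2(OMe)2/aq. Na2B4O7 buffer, 0 °C
Reagents that add atoms: potassium peroxymonosulfate, [K+].[O-]S(=O)(=O)OO
Why: Shi epoxidation; the dioxirane formed from the D-fructose-derived ketone reacts only with the electron-rich trisubstituted C3=C4 alkene and, through its spiro transition state, adds to the face of an E trisubstituted alkene that gives the (R,R)-oxirane, so C3 and C4 are set by the catalyst, the ring being able to turn either alkene face outward.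

**Step 20**
Reactants: 37 epoxide
Product: 38 C1,C8-diol
Conditions: Bu4NF, AcOH (1:1), THF, 0 °C → rt
Reagents that add atoms: none
Why: Fluoride-induced cleavage of both silyl ethers; acetic acid buffers the medium so that the oxirane, the methylene lactone and the C9 angelate (no shift to O8) should survive.

**Step 21**
Reactants: 38 diol
Product: 39 target CNP0348992.8
Conditions: MnO2 (activated, excess), CH2Cl2, rt
Reagents that add atoms: none
Why: Chemoselective MnO2 oxidation of an allylic alcohol; only the C1 hydroxyl is allylic (to C10=C14), so it alone is oxidised to the enone, while the C8 alcohol and the oxirane are left.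

**Compound list**
1 | (R)-carvone | CC(=C)[C@@H]1CC=C(C)C(=O)C1 | starting material
2 | (1R,5R)-cis-carveol | C1C=C(C)[C@H](O)C[C@@H]1C(C)=C | intermediate
3 | C9–C10 epoxide of 2, oxirane cis to the C1 hydroxyl and to the isopropenyl group | C1[C@@H]2O[C@]2(C)[C@H](O)C[C@@H]1C(C)=C | intermediate
4 | tert-butyldimethylsilyl ether of 3 | C1[C@@H]2O[C@]2(C)[C@H](O[Si](C)(C)C(C)(C)C)C[C@@H]1C(C)=C | intermediate
5 | hydroxy selenide (C9 phenylselanyl trans to the tertiary C10 hydroxyl) | C1[C@@H]([Se]c2ccccc2)[C@](C)(O)[C@H](O[Si](C)(C)C(C)(C)C)C[C@@H]1C(C)=C | intermediate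
6 | selenoxide of 5 | C1[C@@H]([Se](=O)c2ccccc2)[C@](C)(O)[C@H](O[Si](C)(C)C(C)(C)C)C[C@@H]1C(C)=C | intermediate
7 | tertiary C10 allylic alcohol with C8=C9 (hydroxyl cis to the silyloxy group) | C1=C[C@](C)(O)[C@H](O[Si](C)(C)C(C)(C)C)C[C@@H]1C(C)=C | intermediate
8 | (4R,6R)-4-(tert-butyldimethylsilyloxy)-3-methyl-6-(prop-1-en-2-yl)cyclohex-2-en-1-one | O=C1C=C(C)[C@H](O[Si](C)(C)C(C)(C)C)C[C@@H]1C(C)=C | intermediate
9 | 4-methoxybenzyl alcohol | COc1ccc(CO)cc1 | starting material
10 | trichloroethylene | ClC=C(Cl)Cl | starting material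
11 | potassium 4-methoxybenzyl oxide | [K+].[O-]Cc1ccc(OC)cc1 | intermediate
12 | dichloroethyne | ClC#CCl | intermediate
13 | (E)-1,2-dichlorovinyl 4-methoxybenzyl ether | COc1ccc(CO/C(Cl)=C\Cl)cc1 | intermediate
14 | chloroethynyl 4-methoxybenzyl ether | ClC#COCc1ccc(OC)cc1 | intermediate
15 | lithium (4-methoxybenzyloxy)ethynide | [Li]C#COCc1ccc(OC)cc1 | intermediate
16 | (1R,4R,6R)-4-(tert-butyldimethylsilyloxy)-1-[(4-methoxybenzyloxy)ethynyl]-3-methyl-6-(prop-1-en-2-yl)cyclohex-2-en-1-ol | O[C@]1(C#COCc2ccc(OC)cc2)C=C(C)[C@H](O[Si](C)(C)C(C)(C)C)C[C@@H]1C(C)=C | intermediate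
17 | (1R,4R,6R)-4-(tert-butyldimethylsilyloxy)-1-[(E)-2-(4-methoxybenzyloxy)ethenyl]-3-methyl-6-(prop-1-en-2-yl)cyclohex-2-en-1-ol | O[C@]1(/C=C/OCc2ccc(OC)cc2)C=C(C)[C@H](O[Si](C)(C)C(C)(C)C)C[C@@H]1C(C)=C | intermediate
18 | potassium alkoxide of 17 | [K+].[O-][C@]1(/C=C/OCc2ccc(OC)cc2)C=C(C)[C@H](O[Si](C)(C)C(C)(C)C)C[C@@H]1C(C)=C | intermediate
19 | potassium enolate of the ten-membered ring (E C7=C8, E C3=C4, Z C9=C10) | [K+].COc1ccc(CO[C@@H]2C/C(C)=C/C[C@@H](O[Si](C)(C)C(C)(C)C)/C(C)=C\C([O-])=C\2)cc1 | intermediate
20 | (2Z,4R,6E,9R)-4-(tert-butyldimethylsilyloxy)-9-(4-methoxybenzyloxy)-3,7-dimethylcyclodeca-2,6-dien-1-one (C8 ketone, C1 silyl ether, C6 ether) | O=C1/C=C(C)\[C@H](O[Si](C)(C)C(C)(C)C)C/C=C(C)/C[C@@H](OCc2ccc(OC)cc2)C1 | intermediate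
21 | tert-butyl bromoacetate | CC(C)(C)OC(=O)CBr | starting material
22 | lithium C7–C8 enolate of 20 | [Li+].COc1ccc(CO[C@@H]2C/C(C)=C/C[C@@H](O[Si](C)(C)C(C)(C)C)/C(C)=C\C([O-])=C2)cc1 | intermediate
23 | keto ester: 20 with CH2CO2t-Bu on C7, trans to the C6 oxygen | O=C1/C=C(C)\[C@H](O[Si](C)(C)C(C)(C)C)C/C=C(C)/C[C@@H](OCc2ccc(OC)cc2)[C@@H]1CC(=O)OC(C)(C)C | intermediate
24 | C8 allylic alcohol (OH syn to O6, trans to C11) | O[C@H]1/C=C(C)\[C@H](O[Si](C)(C)C(C)(C)C)C/C=C(C)/C[C@@H](OCc2ccc(OC)cc2)[C@@H]1CC(=O)OC(C)(C)C | intermediate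
25 | C9–C10 epoxy alcohol (oxirane anti to the C8 hydroxyl) | O[C@H]1[C@@H]2O[C@]2(C)[C@H](O[Si](C)(C)C(C)(C)C)C/C=C(C)/C[C@@H](OCc3ccc(OC)cc3)[C@@H]1CC(=O)OC(C)(C)C | intermediate
26 | C8 triethylsilyl ether of 25 | CC[Si](CC)(CC)O[C@H]1[C@@H]2O[C@]2(C)[C@H](O[Si](C)(C)C(C)(C)C)C/C=C(C)/C[C@@H](OCc3ccc(OC)cc3)[C@@H]1CC(=O)OC(C)(C)C | intermediate
27 | C9 allylic alcohol with C10=C14 (C9–OH anti to the C8 silyloxy group) | CC[Si](CC)(CC)O[C@H]1[C@H](O)C(=C)[C@H](O[Si](C)(C)C(C)(C)C)C/C=C(C)/C[C@@H](OCc2ccc(OC)cc2)[C@@H]1CC(=O)OC(C)(C)C | intermediate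
28 | angelic acid [(Z)-2-methylbut-2-enoic acid] | C/C=C(/C)C(=O)O | starting material
29 | angelic 2,4,6-trichlorobenzoic anhydride | C/C=C(/C)C(=O)OC(=O)c1c(Cl)cc(Cl)cc1Cl | intermediate
30 | C9 angelate of 27 | CC[Si](CC)(CC)O[C@H]1[C@H](OC(=O)/C(C)=C\C)C(=C)[C@H](O[Si](C)(C)C(C)(C)C)C/C=C(C)/C[C@@H](OCc2ccc(OC)cc2)[C@@H]1CC(=O)OC(C)(C)C | intermediate
31 | C6 hydroxy tert-butyl ester | CC[Si](CC)(CC)O[C@H]1[C@H](OC(=O)/C(C)=C\C)C(=C)[C@H](O[Si](C)(C)C(C)(C)C)C/C=C(C)/C[C@@H](O)[C@@H]1CC(=O)OC(C)(C)C | intermediate
32 | trans-fused 6,12-lactone | CC[Si](CC)(CC)O[C@H]1[C@H](OC(=O)/C(C)=C\C)C(=C)[C@H](O[Si](C)(C)C(C)(C)C)C/C=C(C)/C[C@H]2OC(=O)C[C@H]12 | intermediate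
33 | lithium enolate of lactone 32 | [Li+].CC[Si](CC)(CC)O[C@H]1[C@H](OC(=O)/C(C)=C\C)C(=C)[C@H](O[Si](C)(C)C(C)(C)C)C/C=C(C)/C[C@H]2OC([O-])=C[C@H]12 | intermediate
34 | C11 (dimethylamino)methyl lactone (C11 configuration open) | CC[Si](CC)(CC)O[C@H]1[C@H](OC(=O)/C(C)=C\C)C(=C)[C@H](O[Si](C)(C)C(C)(C)C)C/C=C(C)/C[C@H]2OC(=O)C(CN(C)C)[C@H]12 | intermediate
35 | trimethylammonium iodide of 34 | [I-].CC[Si](CC)(CC)O[C@H]1[C@H](OC(=O)/C(C)=C\C)C(=C)[C@H](O[Si](C)(C)C(C)(C)C)C/C=C(C)/C[C@H]2OC(=O)C(C[N+](C)(C)C)[C@H]12 | intermediate
36 | α-methylene lactone | CC[Si](CC)(CC)O[C@H]1[C@H](OC(=O)/C(C)=C\C)C(=C)[C@H](O[Si](C)(C)C(C)(C)C)C/C=C(C)/C[C@H]2OC(=O)C(=C)[C@H]12 | intermediate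
37 | (3R,4R)-epoxide of 36 | CC[Si](CC)(CC)O[C@H]1[C@H](OC(=O)/C(C)=C\C)C(=C)[C@H](O[Si](C)(C)C(C)(C)C)C[C@H]3O[C@]3(C)C[C@H]2OC(=O)C(=C)[C@H]12 | intermediate
38 | C1,C8-diol | O[C@H]1[C@H](OC(=O)/C(C)=C\C)C(=C)[C@H](O)C[C@H]3O[C@]3(C)C[C@H]2OC(=O)C(=C)[C@H]12 | intermediate
39 | CNP0348992.8 (3R,4R,6R,7R,8R,9R) | C=C1C(=O)O[C@@H]2C[C@@]3(C)O[C@@H]3CC(=O)C(=C)[C@@H](OC(=O)/C(C)=C\C)[C@H](O)[C@@H]12 | target

**Totals**
Total steps: 21. Longest linear sequence: 20 steps (steps 1–5 and 7–21 from (R)-carvone; step 6 is a one-step side branch).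

**Steps most likely to fail**

Step 9. The potassium enolate may expel 4-methoxybenzyl oxide by E1cB elimination, or the bis-allylic alkoxide may fragment before it rearranges. The fallback removes the negative charge from the rearrangement. It sets out from 17, which is silylated (Me3SiCl, imidazole, CH2Cl2) to the trimethylsilyl ether of the dienol F1. Heating F1 in toluene (sealed tube, about 180 °C) runs the neutral siloxy-Cope rearrangement through the same chair and gives the ten-membered trimethylsilyl enol ether F2. Bu4NF/AcOH at −20 °C then cleaves the enol ether, and the route is rejoined at 20.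

Step 19. The ten-membered ring may hold the C3=C4 alkene so that the face matched to the catalyst is turned inward, which would give poor facial selectivity or slow conversion.

Step 10. Regenerating the enolate from the isolated ketone may give poor facial selectivity at C7, and the C6 ether may be lost by β-elimination. The fallback uses the enolate as the rearrangement delivers it. It sets out from 17: KN(SiMe3)2/18-crown-6 (no excess base) forms 18, which rearranges to the E ring enolate 19, and 21 is added at −78 °C. In the chair-derived conformer only the outer face at C7 is open, and attack there gives the trans relation to O6; the route is rejoined at 23. It makes no new compound (F0).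

**Further compounds**
F1 | step 9 | trimethylsilyl ether of dienol 17 | C[Si](C)(C)O[C@]1(/C=C/OCc2ccc(OC)cc2)C=C(C)[C@H](O[Si](C)(C)C(C)(C)C)C[C@@H]1C(C)=C
F2 | step 9 | ten-membered trimethylsilyl enol ether (E C7=C8) | COc1ccc(CO[C@@H]2C/C(C)=C/C[C@@H](O[Si](C)(C)C(C)(C)C)/C(C)=C\C(O[Si](C)(C)C)=C\2)cc1
F0 | step 10 | none | none
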